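## Structural features

The target is a monocyclic oxane (O1, C2–C6). C2 carries a 4-hydroxyphenyl group, C3 an (E)-3-(4-hydroxyphenyl)prop-2-enyl chain, and C5 a hydroxy(4-hydroxyphenyl)methyl group whose carbinol carbon is called C7 here; C4 and C6 are methylene groups. Four stereocentres stand in two adjacent pairs, C2/C3 inside the ring and C5/C7 across the exocyclic bond. The configuration read from the SMILES is 2R,3S,5R,7R, with the three ring substituents all cis. In a chair this array forces either the C2 aryl group axial or the C3 and C5 groups syn-diaxial, so the all-cis arrangement is not the preferred one at C5 and must be made and kept under kinetic control whenever C5 is α to a carbonyl group. The fragile groups are the three free phenols, the E-styrene (which forbids any hydrogenation once it is in place) and two para-hydroxybenzylic C–O bonds, C2–O1 and C7–OH, which ionise to quinone methides under acid or strong base. The real difficulty is the absolute control of the C2/C3 pair and its relay to C5 and C7 without passing through a benzylic cation. The key step uses the fact that O1–C2 and C3–C4 are a 1,3-related pair of ring bonds: cutting both is a retro-[4+2] that turns C2=C3 into a Z-configured para-oxygenated styrene and O1=C6–C5=C4 into an oxadiene whose ester on C5 is the latent C7. The cis relationship of C2 and C3 is then the Z geometry of that styrene.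

## Logic of the disconnections

18 ⇒ 17. The three phenolic O–H bonds are traced back to three identical O–Si bonds. Free phenols would quench the organometallic, hydride and Lewis-acid steps, and one common silyl type allows a single closing operation. The gain is that the phenol/benzylic-carbinol combination exists only in the last flask. The demand is a buffered fluoride source that never builds up phenoxide or acid.

17 ⇒ 15 + 16, then 15 ⇒ 14. The C7–aryl bond is cut, so the most acid-sensitive centre is created in the penultimate step and needs no protection. The aryl nucleophile 16 comes from 2, which the route already makes. One arene and one stereocentre are removed. The forward step must choose one face of the formyl group, for which O1 is the only handle (chelation), and must not epimerise C5. 15 goes back to 14 by raising C7 to the ester oxidation level that the cycloaddition delivers.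

14 ⇒ 12 + 13. The styrene C=C bond is cut. Cross-metathesis forms this bond under thermodynamic E-control, tolerates the ester and the silyl ethers, and uses a purchasable partner. The second arene is removed. The forward step must avoid double-bond migration and homodimerisation.

12 ⇒ 11 ⇒ 10. The terminal C=CH2 bond is cut to a formyl group, and the formyl group is traced to a silyl-protected primary alcohol. This keeps the C3 arm at the two-carbon length that the alkynol supplies. The demand is that the primary silyl ether be oxidised while the aryl silyl ether stays, which is why the two silyl groups are chosen to be different. No stereocentre is α to this aldehyde, so C3 is safe.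

10 ⇒ 9. The C5–H and C6–H bonds are removed to restore the C5=C6 enol-ether double bond of a cycloadduct. This removes the C5 stereocentre and leaves the C2/C3 pair as the only stereochemical content. The forward hydrogenation must add to the face opposite the two cis substituents and must spare the benzylic C2–O1 bond. It has to come before the styrene is installed.

9 ⇒ 6 + 8, then 8 ⇒ 7. The ring bonds O1–C2 and C3–C4 are cut together. The ring and both ring stereocentres disappear in one operation and two achiral, open-chain pieces remain. The forward cycloaddition must place oxygen on the benzylic carbon, keep the Z geometry, and select one enantioface. Because 8 dimerises, it is made from 7 immediately before use.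

6 ⇒ 5 ⇒ 4 ⇒ 2 + 3, then 2 ⇒ 1. Two syn C–H bonds of the alkene, the primary O–Si bond, the aryl–alkynyl C–C bond and the phenolic O–Si bond are cut in turn. An alkyne is the most reliable source of a Z-alkene, and the aryl–alkyne bond is a standard cross-coupling. In 6 the primary oxygen carries a triethylsilyl group and the phenol oxygen a tert-butyldimethylsilyl group. Both are too weakly Lewis basic to compete for the catalyst, and they can be told apart later. The semi-reduction must stop at the alkene and give high Z purity, because any E-alkene becomes the trans C2/C3 isomer.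

## Other disconnections considered

Alternative 1: The cuts are C2–C3 and C5–C7, the bonds that join each carbinol carbon to a five-carbon chain whose terminal acyl carbons become C6 and the methylene on C3. In the forward sense the glutaryl bis-imide A1 (1,5-bis[(4R)-4-benzyl-2-oxo-1,3-oxazolidin-3-yl]pentane-1,5-dione) is enolised twice under magnesium-halide soft-enolisation conditions. Each enolate adds to 4-(tert-butyldimethylsilyloxy)benzaldehyde A2 in the anti sense to give the twofold-symmetric anti,anti bis-aldol adduct A3.
- In favour: one auxiliary-controlled operation of an established type would set C2, C3, C5 and C7 together with a predictable absolute sense. The hidden symmetry is real, because the C2/C3 and C7/C5 pairs of the target map onto each other. The aldehyde is non-enolisable, as this aldol variant requires. Since the two ends of A3 are homotopic, closing either hydroxyl onto the far acyl carbon gives the same six-membered ring, so desymmetrisation costs no selectivity.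
- Against: the key step closes no ring and leaves both acyl carbons at the wrong oxidation level. One must be reduced to the C6 methylene after lactonisation, typically through an oxocarbenium ion, which threatens the benzylic C2–O1 bond. The other must be reduced and extended by one carbon before the styrene can be attached. The electron-rich aldehyde should react sluggishly, the second aldol must occur on a more hindered mono-adduct, and two equivalents of auxiliary are consumed.
- Comparison: on certainty of relative and absolute configuration this alternative is the better plan, since it needs no new enantioselective method, whereas the chosen plan sets C2/C3 with an untested catalyst–substrate pair and C5 and C7 by substrate control. On mechanism both rely on a metal-bound carbonyl, and the aldol has the firmer precedent. On structural fit and step economy the chosen plan is better: 9 already contains the ring, the C5 carboxyl at the right place and the C3 arm at the right length.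

Alternative 2: The cut is O1–C2 alone, with the bond from C2 to a malonyl carbon in a cyclopropane as latent electrophile. In the cyclopropane diester A4 (cis aryl/alkyl, aryl oxygen as a mesylate, C5 and C7 already in the tether) the primary hydroxyl on C6 attacks the benzylic ring carbon under Lewis-acid activation in a 6-exo-tet opening with inversion, giving the all-cis oxane A5.
- In favour: Lewis-acid opening of donor–acceptor cyclopropanes by alcohols with inversion is an established reaction type, so on precedent for the ring-forming event this alternative is better than the chosen key step. The opening is stereospecific, and the C5/C7 pair is carried in unchanged.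
- Against: A4 already holds every stereocentre of the target plus a cis-trisubstituted cyclopropane. The problem is moved into an enantioselective cis-cyclopropanation of a Z-aryl alkene, which is no easier than the cycloaddition of the chosen plan. The donor aryl group must be detuned as a mesylate to keep the opening SN2-like, which later costs a protecting-group exchange on a phenol under forcing conditions. The malonyl group must lose one ester (Krapcho dealkoxycarbonylation at high temperature) and be reduced before olefination.
- Comparison: both plans make O1–C2 at the benzylic carbon, start from a Z-configured aryl alkene, and share the hazard that a free benzylic cation would scramble C2. The chosen plan makes two ring bonds from two achiral pieces and leaves C5 and C7 for later, while A5 arrives with all four centres set, which is an equal or better result at that stage. On step economy the alternative is clearly longer.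

Alternative 3: The cuts are O1–C6 and C5–C6, with C6 excised as a one-carbon electrophile, while C7 and the terminal carbon of the C3 arm are joined in a cyclohexene. The carbinol A6 ((R)-[4-(tert-butyldimethylsilyloxy)phenyl][(1S)-cyclohex-3-en-1-yl]methanol) condenses with formaldehyde A7 under acid to a methylene oxocarbenium ion. The ring alkene attacks it (Prins or oxonium-ene closure) to give the 3-oxabicyclo[3.3.1]non-6-ene A8. Later oxidative cleavage of the alkene would release the C7 aldehyde and the C3 acetaldehyde arm together.
- In favour: the bicycle can only form with C3 and C5 cis, and a chair-like closure puts the aryl group equatorial and therefore cis to the C3 arm. On the cis C3/C5 relationship this alternative is more secure than the hydrogenation of the chosen plan. The absolute configuration would come from an established asymmetric ketone reduction, the building blocks are cheap, and one cleavage unveils both carbonyl handles at the correct chain length, which on paper is equal or better in step economy.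
- Against: acid and a para-silyloxybenzylic carbinol are a poor match, since ionisation at the future C2 competes with oxocarbenium formation and would racemise it. The ring stereocentre of A6 must be set relative to the carbinol, which is a second stereochemical problem. The cation formed after C–C bond formation is secondary and unstabilised, so the position of the new alkene is not assured. After cleavage two aldehydes must be told apart, one of them α-branched and prone to epimerise at C5 toward the more stable trans isomer.
- Comparison: the chosen plan avoids charge at benzylic positions and delivers differentiated handles (ester and silyl ether) from the start, whereas this alternative needs the very cation chemistry that the target's C–O bonds tolerate least. It would be shorter only if the two aldehydes could be differentiated cleanly.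

Key step: step 5

Remark: ring locants of the target (O1, C2 aryl-bearing, C3, C4, C5, C6; C7 is the carbinol carbon) are kept for every intermediate. The descriptor at C3 changes from R (9–11) to S (12 onward) only because substituent priorities change; TBS = tert-butyldimethylsilyl, TES = triethylsilyl, TBSO and TESO are the corresponding silyloxy groups.

Assumption: both antipodes of the aminoindanol-derived ligand of the chromium catalyst can be bought, and the antipode that leads to 9 is taken to be fixed by a test reaction.

## Route

Step 1
Reactants: 1 4-iodophenol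
Product: 2 tert-butyl(4-iodophenoxy)dimethylsilane
Conditions: TBSCl, imidazole, DMF, rt
Reagents that add atoms: tert-butyldimethylsilyl chloride, CC(C)(C)[Si](C)(C)Cl
Why: Imidazole-promoted silylation of a phenol; the aryl TBS ether survives the coupling, hydride and Grignard steps and leaves with fluoride at the end.

Step 2
Reactants: 2 tert-butyl(4-iodophenoxy)dimethylsilane; 3 but-3-yn-1-ol
Product: 4 4-[4-(TBSO)phenyl]but-3-yn-1-ol
Conditions: PdCl2(PPh3)2 (2 mol%), CuI (4 mol%), Et3N, THF, rt
Reagents that add atoms: none
Why: Sonogashira coupling of an aryl iodide with a terminal alkyne runs at room temperature, and the free primary alcohol does not interfere.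

Step 3
Reactants: 4 4-[4-(TBSO)phenyl]but-3-yn-1-ol
Product: 5 tert-butyldimethyl{4-[4-(TESO)but-1-yn-1-yl]phenoxy}silane
Conditions: Et3SiCl, imidazole, CH2Cl2, 0 °C
Reagents that add atoms: chlorotriethylsilane, CC[Si](CC)(CC)Cl
Why: Silylation of the primary alcohol; TES is chosen because a silyl ether will not compete for the Lewis acid in step 5, it differs from the aryl TBS ether, and it can be oxidised directly in step 7.

Step 4
Reactants: 5 tert-butyldimethyl{4-[4-(TESO)but-1-yn-1-yl]phenoxy}silane
Product: 6 (Z)-1-[4-(TBSO)phenyl]-4-(TESO)but-1-ene
Conditions: H2 (1 atm), Pd/CaCO3 poisoned with Pb(OAc)2 (Lindlar catalyst), quinoline, EtOAc–hexane, rt, stopped after one equivalent of H2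
Reagents that add atoms: none
Why: Lindlar semi-hydrogenation adds H2 syn to the alkyne on the poisoned palladium surface and gives the Z-alkene; quinoline and control of the H2 uptake limit over-reduction and Z-to-E isomerisation.

Step 5
Reactants: 7 methyl 2-(hydroxymethyl)acrylate; 6 (Z)-1-[4-(TBSO)phenyl]-4-(TESO)but-1-ene
Product: 9 methyl (2R,3R)-2-[4-(TBSO)phenyl]-3-[2-(TESO)ethyl]-3,4-dihydro-2H-pyran-5-carboxylate, via methyl 2-formylacrylate 8 (not isolated)
Conditions: (a) 7 (3 equiv), Dess–Martin periodinane, NaHCO3, CH2Cl2, 0 °C; pentane, cold filtration under argon; (b) filtrate added slowly to 6, [Cr(L)Cl] (10 mol%, trivalent chromium; L = Schiff-base dianion from 3-(1-adamantyl)-2-hydroxy-5-methylbenzaldehyde and one antipode of cis-1-aminoindan-2-ol), 4 Å molecular sieves, toluene, −20 → 0 °C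
Reagents that add atoms: none
Why: Proposed new method: the chromium centre of [Cr(L)Cl] binds the formyl oxygen of 8 and lowers the LUMO of the oxadiene O1=C6–C5=C4, which combines with the HOMO of the Z-styrene in a concerted but asynchronous inverse-demand oxa-[4+2] cycloaddition in which C3–C4 (to the unsubstituted acrylate terminus) runs ahead of O1–C2 and the partial positive charge at benzylic C2 is stabilised by the para silyloxy group. The closest known reaction type is the inverse-demand oxa-Diels–Alder reaction of 2-formylacrylates and enals with vinyl ethers or 4-alkoxystyrenes, including enantioselective versions under chiral Schiff-base CrCl complexes (trivalent chromium); new here is a Z-1,2-disubstituted styrene as the 2π partner under enantiocontrol. The dihydropyran ring is closed by intermolecular [4π+2π] cycloaddition, both σ-bonds being made in one event that is suprafacial on each component, and not by cyclisation of a chain. C2 and C3 are the only new stereocentres: their cis relationship is the Z geometry of 6 carried through the suprafacial addition, and their absolute sense (2R,3R) comes from the chiral ligand. No endo/exo diastereomers arise because C4, C5 and C6 carry no stereocentre in 9. The step needs regiocontrol (oxygen to the benzylic carbon), which the donor-polarised styrene supplies; retention of the Z geometry, which a non-polar medium and low temperature favour by keeping the benzylic cation from becoming a free intermediate; and one enantioface, which only the catalyst can give. Slow addition of the cold solution of 8, used in excess, keeps its self-dimerisation behind the cross reaction, and the two silyl ethers are too weakly Lewis basic to compete for chromium.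

Step 6
Reactants: 9 methyl (2R,3R)-2-[4-(TBSO)phenyl]-3-[2-(TESO)ethyl]-3,4-dihydro-2H-pyran-5-carboxylate
Product: 10 methyl (2R,3R,5R)-2-[4-(TBSO)phenyl]-3-[2-(TESO)ethyl]oxane-5-carboxylate
Conditions: H2 (1–3 atm), 5% Pd/C, Et3N (0.1 equiv), EtOAc, rt
Reagents that add atoms: none
Why: Heterogeneous syn-hydrogenation of the enol-ether double bond of a 5-alkoxycarbonyl dihydropyran; the catalyst is approached from the face opposite the cis C2/C3 substituents, so the new C5–H bond forms trans to them and the ester ends up cis to both (5R), while Et3N suppresses hydrogenolysis of the benzylic C2–O1 bond.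

Step 7
Reactants: 10 methyl (2R,3R,5R)-2-[4-(TBSO)phenyl]-3-[2-(TESO)ethyl]oxane-5-carboxylate
Product: 11 methyl (2R,3R,5R)-2-[4-(TBSO)phenyl]-3-(2-oxoethyl)oxane-5-carboxylate
Conditions: (COCl)2 (4 equiv), DMSO (8 equiv), CH2Cl2, −78 → −40 °C; Et3N, −78 → 0 °C
Reagents that add atoms: none
Why: Swern oxidation applied directly to a primary triethylsilyl ether: chlorodimethylsulfonium chloride desilylates the primary ether in situ to the alkoxysulfonium ion, which Et3N collapses to the aldehyde; the aryl TBS ether and the ester are inert, and no stereocentre is α to the new carbonyl.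

Step 8
Reactants: 11 methyl (2R,3R,5R)-2-[4-(TBSO)phenyl]-3-(2-oxoethyl)oxane-5-carboxylate
Product: 12 methyl (2R,3S,5R)-2-[4-(TBSO)phenyl]-3-(prop-2-en-1-yl)oxane-5-carboxylate
Conditions: Ph3PCH3Br, KN(SiMe3)2, THF, 0 °C; then 11, −78 → 0 °C
Reagents that add atoms: methyltriphenylphosphonium bromide, C[P+](c1ccccc1)(c1ccccc1)c1ccccc1.[Br-]
Why: Wittig methylenation with the non-stabilised ylide at low temperature; the ester is not attacked, and C3 is β to the aldehyde and cannot epimerise.

Step 9
Reactants: 12 methyl (2R,3S,5R)-2-[4-(TBSO)phenyl]-3-(prop-2-en-1-yl)oxane-5-carboxylate; 13 tert-butyl(4-ethenylphenoxy)dimethylsilane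
Product: 14 methyl (2R,3S,5R)-2-[4-(TBSO)phenyl]-3-{(E)-3-[4-(TBSO)phenyl]prop-2-en-1-yl}oxane-5-carboxylate
Conditions: 13 (3 equiv), second-generation Hoveyda–Grubbs catalyst RuCl2(H2IMes)(=CH-C6H4-2-OiPr) (5 mol%), 1,4-benzoquinone (10 mol%), CH2Cl2, 40 °C
Reagents that add atoms: none
Why: Olefin cross-metathesis of a terminal alkene with a styrene; reversible metathesis settles on the E-1,2-disubstituted styrene under thermodynamic control, ethene escapes, excess 13 outruns homodimerisation of 12, and benzoquinone suppresses ruthenium-hydride double-bond migration.

Step 10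
Reactants: 14 methyl (2R,3S,5R)-2-[4-(TBSO)phenyl]-3-{(E)-3-[4-(TBSO)phenyl]prop-2-en-1-yl}oxane-5-carboxylate
Product: 15 (2R,3S,5R)-2-[4-(TBSO)phenyl]-3-{(E)-3-[4-(TBSO)phenyl]prop-2-en-1-yl}oxane-5-carbaldehyde
Conditions: iBu2AlH (1.1 equiv), CH2Cl2, −78 °C; MeOH, then aq. potassium sodium tartrate; used crude at once
Reagents that add atoms: none
Why: Partial reduction of a methyl ester with iBu2AlH at −78 °C; the tetrahedral aluminium hemiacetal is held by coordination to the β-oxygen O1 and collapses only on work-up, and a cold neutral work-up with immediate use keeps C5 from epimerising.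

Step 11
Reactants: 15 (2R,3S,5R)-2-[4-(TBSO)phenyl]-3-{(E)-3-[4-(TBSO)phenyl]prop-2-en-1-yl}oxane-5-carbaldehyde; 2 tert-butyl(4-iodophenoxy)dimethylsilane
Product: 17 (R)-[4-(TBSO)phenyl]{(2R,3S,5R)-2-[4-(TBSO)phenyl]-3-[(E)-3-(4-(TBSO)phenyl)prop-2-en-1-yl]oxan-5-yl}methanol, via [4-(TBSO)phenyl]magnesium iodide 16 (not isolated)
Conditions: (a) 2, Mg turnings, Et2O, rt; (b) 15, MgBr2·OEt2 (2 equiv), CH2Cl2, −78 °C, then 16 (1.5 equiv), −78 → −40 °C; aq. NH4Cl
Reagents that add atoms: none
Why: Grignard formation followed by chelation-controlled addition to a β-alkoxy aldehyde (Cram chelate model): magnesium bridges the formyl oxygen and ring O1 in a six-membered chelate with the formyl group axial, and the aryl group adds to the face turned away from the C4 arm, which sets (R) at C7; a Felkin–Anh arrangement with the substituted C4 arm as the large group predicts the same sense.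

Step 12
Reactants: 17 (R)-[4-(TBSO)phenyl]{(2R,3S,5R)-2-[4-(TBSO)phenyl]-3-[(E)-3-(4-(TBSO)phenyl)prop-2-en-1-yl]oxan-5-yl}methanol
Product: 18 4-[(E)-3-{(2R,3S,5R)-5-[(R)-hydroxy(4-hydroxyphenyl)methyl]-2-(4-hydroxyphenyl)oxan-3-yl}prop-1-en-1-yl]phenol
Conditions: Bu4NF (3.5 equiv), AcOH (3.5 equiv), THF, 0 °C
Reagents that add atoms: none
Why: Fluoride cleavage of three aryl silyl ethers; the acetic acid buffer keeps the phenoxide concentration low so that neither the C7 carbinol nor the C2–O1 bond ionises to a quinone methide, and the carbinol, the oxane and the E-styrene are untouched.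

## Compound list

1 | 4-iodophenol | Oc1ccc(I)cc1 | starting material
2 | tert-butyl(4-iodophenoxy)dimethylsilane | CC(C)(C)[Si](C)(C)Oc1ccc(I)cc1 | intermediate
3 | but-3-yn-1-ol | C#CCCO | starting material
4 | 4-[4-(tert-butyldimethylsilyloxy)phenyl]but-3-yn-1-ol | CC(C)(C)[Si](C)(C)Oc1ccc(C#CCCO)cc1 | intermediate
5 | tert-butyldimethyl{4-[4-(triethylsilyloxy)but-1-yn-1-yl]phenoxy}silane | CC[Si](CC)(CC)OCCC#Cc1ccc(O[Si](C)(C)C(C)(C)C)cc1 | intermediate
6 | (Z)-1-[4-(tert-butyldimethylsilyloxy)phenyl]-4-(triethylsilyloxy)but-1-ene | CC[Si](CC)(CC)OCC/C=C\c1ccc(O[Si](C)(C)C(C)(C)C)cc1 | intermediate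
7 | methyl 2-(hydroxymethyl)acrylate | C=C(CO)C(=O)OC | starting material
8 | methyl 2-formylacrylate (not isolated) | C=C(C=O)C(=O)OC | intermediate
9 | methyl (2R,3R)-2-[4-(tert-butyldimethylsilyloxy)phenyl]-3-[2-(triethylsilyloxy)ethyl]-3,4-dihydro-2H-pyran-5-carboxylate (2,3-cis) | CC[Si](CC)(CC)OCC[C@H]1CC(C(=O)OC)=CO[C@H]1c1ccc(O[Si](C)(C)C(C)(C)C)cc1 | intermediate
10 | methyl (2R,3R,5R)-2-[4-(tert-butyldimethylsilyloxy)phenyl]-3-[2-(triethylsilyloxy)ethyl]oxane-5-carboxylate (all-cis) | CC[Si](CC)(CC)OCC[C@H]1C[C@@H](C(=O)OC)CO[C@H]1c1ccc(O[Si](C)(C)C(C)(C)C)cc1 | intermediate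
11 | methyl (2R,3R,5R)-2-[4-(tert-butyldimethylsilyloxy)phenyl]-3-(2-oxoethyl)oxane-5-carboxylate (all-cis) | O=CC[C@H]1C[C@@H](C(=O)OC)CO[C@H]1c1ccc(O[Si](C)(C)C(C)(C)C)cc1 | intermediate
12 | methyl (2R,3S,5R)-2-[4-(tert-butyldimethylsilyloxy)phenyl]-3-(prop-2-en-1-yl)oxane-5-carboxylate (all-cis) | C=CC[C@H]1C[C@@H](C(=O)OC)CO[C@H]1c1ccc(O[Si](C)(C)C(C)(C)C)cc1 | intermediate
13 | tert-butyl(4-ethenylphenoxy)dimethylsilane [4-(tert-butyldimethylsilyloxy)styrene] | C=Cc1ccc(O[Si](C)(C)C(C)(C)C)cc1 | starting material
14 | methyl (2R,3S,5R)-2-[4-(tert-butyldimethylsilyloxy)phenyl]-3-{(E)-3-[4-(tert-butyldimethylsilyloxy)phenyl]prop-2-en-1-yl}oxane-5-carboxylate (all-cis) | CC(C)(C)[Si](C)(C)Oc1ccc(/C=C/C[C@H]2C[C@@H](C(=O)OC)CO[C@H]2c2ccc(O[Si](C)(C)C(C)(C)C)cc2)cc1 | intermediate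
15 | (2R,3S,5R)-2-[4-(tert-butyldimethylsilyloxy)phenyl]-3-{(E)-3-[4-(tert-butyldimethylsilyloxy)phenyl]prop-2-en-1-yl}oxane-5-carbaldehyde (all-cis) | CC(C)(C)[Si](C)(C)Oc1ccc(/C=C/C[C@H]2C[C@@H](C=O)CO[C@H]2c2ccc(O[Si](C)(C)C(C)(C)C)cc2)cc1 | intermediate
16 | [4-(tert-butyldimethylsilyloxy)phenyl]magnesium iodide (not isolated) | CC(C)(C)[Si](C)(C)Oc1ccc([Mg]I)cc1 | intermediate
17 | (R)-[4-(tert-butyldimethylsilyloxy)phenyl]{(2R,3S,5R)-2-[4-(tert-butyldimethylsilyloxy)phenyl]-3-[(E)-3-[4-(tert-butyldimethylsilyloxy)phenyl]prop-2-en-1-yl]oxan-5-yl}methanol | CC(C)(C)[Si](C)(C)Oc1ccc(/C=C/C[C@H]2C[C@@H]([C@@H](O)c3ccc(O[Si](C)(C)C(C)(C)C)cc3)CO[C@H]2c2ccc(O[Si](C)(C)C(C)(C)C)cc2)cc1 | intermediate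
18 | 4-[(E)-3-{(2R,3S,5R)-5-[(R)-hydroxy(4-hydroxyphenyl)methyl]-2-(4-hydroxyphenyl)oxan-3-yl}prop-1-en-1-yl]phenol | Oc1ccc(/C=C/C[C@H]2C[C@@H]([C@@H](O)c3ccc(O)cc3)CO[C@H]2c2ccc(O)cc2)cc1 | target

## Step count and least certain steps

Total step count: 12. Longest linear sequence: 12 steps (1 to 18). Compounds 3, 7 and 13 and the second portion of 2 enter as side inputs without steps of their own.

Step 5 (key step, proposed new method).
- What may go wrong: a drift from the concerted path to a stepwise ionic one, in which bond rotation at a long-lived benzylic cation erases the Z geometry and gives the trans C2/C3 isomer. The other risks are weak enantiofacial discrimination, because a Z-styrene has not been paired with a chromium-bound 2-formylacrylate, and self-dimerisation of 8 or Lewis-acid isomerisation of 6 outrunning the cross reaction.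
- Fallback (known chemistry): it sets out from 6 and from 8 (made from 7 as in step 5). The cycloaddition is run without chiral control, thermally in toluene or with a catalytic achiral lanthanide Lewis acid such as Eu(fod)3. This is the known oxa-Diels–Alder reaction of 2-formylacrylates with 4-oxygenated styrenes and should keep the cis relationship. The product is the racemate, that is 9 together with its mirror image methyl (2S,3S)-2-[4-(tert-butyldimethylsilyloxy)phenyl]-3-[2-(triethylsilyloxy)ethyl]-3,4-dihydro-2H-pyran-5-carboxylate F1. The two are separated by preparative chromatography on a chiral stationary phase, and the route is rejoined at 9.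

Step 6.
- What may go wrong: poor facial selectivity if the half-chair does not shield one face of the C5=C6 bond enough, and hydrogenolysis of the electron-rich benzylic C2–O1 bond on palladium.
- Fallback: it sets out from 9. The hydrogenation mixture is separated and the unwanted C5 epimer, methyl (2R,3R,5S)-2-[4-(tert-butyldimethylsilyloxy)phenyl]-3-[2-(triethylsilyloxy)ethyl]oxane-5-carboxylate F2, is converted to its ester enolate (LiN(iPr)2, THF, −78 °C, short contact time). The enolate is protonated under kinetic control with the hindered phenol 2,6-di-tert-butyl-4-methylphenol from the face opposite the C2/C3 substituents, which returns the material to the route at 10.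

Step 11.
- What may go wrong: insufficient facial selectivity at the formyl group, because the chelate requires the formyl group axial next to the axial C3 arm and may be poorly populated, and base-induced epimerisation of C5 before addition.
- Fallback: it sets out from 15. The addition is run without regard to selectivity, and the mixture of 17 and its epimer (S)-[4-(tert-butyldimethylsilyloxy)phenyl]{(2R,3S,5R)-2-[4-(tert-butyldimethylsilyloxy)phenyl]-3-[(E)-3-[4-(tert-butyldimethylsilyloxy)phenyl]prop-2-en-1-yl]oxan-5-yl}methanol F3 is oxidised with Dess–Martin periodinane (NaHCO3, CH2Cl2) to the aryl ketone [4-(tert-butyldimethylsilyloxy)phenyl]{(2R,3S,5R)-2-[4-(tert-butyldimethylsilyloxy)phenyl]-3-[(E)-3-[4-(tert-butyldimethylsilyloxy)phenyl]prop-2-en-1-yl]oxan-5-yl}methanone F4. Reagent-controlled Corey–Bakshi–Shibata reduction (the 2-methyl-CBS-oxazaborolidine enantiomer that delivers the (R)-carbinol, catecholborane, toluene, −78 °C; aryl as the large group) returns the material to the route at 17.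

Step 10.
- What may go wrong: over-reduction to the primary alcohol if the aluminium hemiacetal collapses early, and epimerisation of C5 in the free aldehyde toward the more stable trans isomer during work-up.
- Fallback: it sets out from 14. Full reduction with LiBH4 (THF, 0 °C) gives the primary alcohol {(2R,3S,5S)-2-[4-(tert-butyldimethylsilyloxy)phenyl]-3-[(E)-3-[4-(tert-butyldimethylsilyloxy)phenyl]prop-2-en-1-yl]oxan-5-yl}methanol F5, which has the same geometry as 14 (the C5 descriptor changes by priority only). Buffered Dess–Martin oxidation (NaHCO3, CH2Cl2, 0 °C) returns the material to the route at 15.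

Step 9.
- What may go wrong: double-bond migration of the terminal alkene before metathesis, which shortens the chain by one carbon, and consumption of 13 by homodimerisation so that conversion stalls.
- Fallback: it sets out from 11 and bypasses 12. Takai olefination (CrCl2, divalent chromium, CHI3, THF–dioxane, 0 °C) gives the E-vinyl iodide methyl (2R,3R,5R)-2-[4-(tert-butyldimethylsilyloxy)phenyl]-3-[(E)-3-iodoprop-2-en-1-yl]oxane-5-carboxylate F6. Suzuki–Miyaura coupling with commercial 4-(tert-butyldimethylsilyloxy)phenylboronic acid (Pd(PPh3)4, K3PO4, THF–H2O, rt) proceeds with retention of the alkene geometry and returns the material to the route at 14.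

## Further compounds

F1 | step 5 | methyl (2S,3S)-2-[4-(tert-butyldimethylsilyloxy)phenyl]-3-[2-(triethylsilyloxy)ethyl]-3,4-dihydro-2H-pyran-5-carboxylate (mirror image of 9) | CC[Si](CC)(CC)OCC[C@@H]1CC(C(=O)OC)=CO[C@@H]1c1ccc(O[Si](C)(C)C(C)(C)C)cc1
F2 | step 6 | methyl (2R,3R,5S)-2-[4-(tert-butyldimethylsilyloxy)phenyl]-3-[2-(triethylsilyloxy)ethyl]oxane-5-carboxylate (C5 epimer of 10) | CC[Si](CC)(CC)OCC[C@H]1C[C@H](C(=O)OC)CO[C@H]1c1ccc(O[Si](C)(C)C(C)(C)C)cc1
F3 | step 11 | (S)-[4-(tert-butyldimethylsilyloxy)phenyl]{(2R,3S,5R)-2-[4-(tert-butyldimethylsilyloxy)phenyl]-3-[(E)-3-[4-(tert-butyldimethylsilyloxy)phenyl]prop-2-en-1-yl]oxan-5-yl}methanol (C7 epimer of 17) | CC(C)(C)[Si](C)(C)Oc1ccc(/C=C/C[C@H]2C[C@@H]([C@H](O)c3ccc(O[Si](C)(C)C(C)(C)C)cc3)CO[C@H]2c2ccc(O[Si](C)(C)C(C)(C)C)cc2)cc1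
F4 | step 11 | [4-(tert-butyldimethylsilyloxy)phenyl]{(2R,3S,5R)-2-[4-(tert-butyldimethylsilyloxy)phenyl]-3-[(E)-3-[4-(tert-butyldimethylsilyloxy)phenyl]prop-2-en-1-yl]oxan-5-yl}methanone | CC(C)(C)[Si](C)(C)Oc1ccc(/C=C/C[C@H]2C[C@@H](C(=O)c3ccc(O[Si](C)(C)C(C)(C)C)cc3)CO[C@H]2c2ccc(O[Si](C)(C)C(C)(C)C)cc2)cc1
F5 | step 10 | {(2R,3S,5S)-2-[4-(tert-butyldimethylsilyloxy)phenyl]-3-[(E)-3-[4-(tert-butyldimethylsilyloxy)phenyl]prop-2-en-1-yl]oxan-5-yl}methanol (all-cis, geometry of 14) | CC(C)(C)[Si](C)(C)Oc1ccc(/C=C/C[C@H]2C[C@@H](CO)CO[C@H]2c2ccc(O[Si](C)(C)C(C)(C)C)cc2)cc1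
F6 | step 9 | methyl (2R,3R,5R)-2-[4-(tert-butyldimethylsilyloxy)phenyl]-3-[(E)-3-iodoprop-2-en-1-yl]oxane-5-carboxylate (all-cis, geometry of 11) | I/C=C/C[C@H]1C[C@@H](C(=O)OC)CO[C@H]1c1ccc(O[Si](C)(C)C(C)(C)C)cc1
A1 | alternative 1 | 1,5-bis[(4R)-4-benzyl-2-oxo-1,3-oxazolidin-3-yl]pentane-1,5-dione | O=C(CCCC(=O)N1[C@H](Cc2ccccc2)COC1=O)N1[C@H](Cc2ccccc2)COC1=O
A2 | alternative 1 | 4-(tert-butyldimethylsilyloxy)benzaldehyde | CC(C)(C)[Si](C)(C)Oc1ccc(C=O)cc1
A3 | alternative 1 | twofold-symmetric anti,anti bis-aldol adduct of A1 with two molecules of A2 | O=C(N1[C@H](Cc2ccccc2)COC1=O)[C@H]([C@@H](O)c1ccc(O[Si](C)(C)C(C)(C)C)cc1)C[C@@H]([C@@H](O)c1ccc(O[Si](C)(C)C(C)(C)C)cc1)C(=O)N1[C@H](Cc2ccccc2)COC1=O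
A4 | alternative 2 | dimethyl 2,3-cis-2-[4-(methanesulfonyloxy)phenyl]-3-{2-(hydroxymethyl)-3-(tert-butyldimethylsilyloxy)-3-[4-(tert-butyldimethylsilyloxy)phenyl]propyl}cyclopropane-1,1-dicarboxylate (configuration as in the SMILES) | COC(=O)C1(C(=O)OC)[C@H](c2ccc(OS(C)(=O)=O)cc2)[C@@H]1C[C@H](CO)[C@@H](O[Si](C)(C)C(C)(C)C)c1ccc(O[Si](C)(C)C(C)(C)C)cc1
A5 | alternative 2 | all-cis 2-[4-(methanesulfonyloxy)phenyl]-3-[bis(methoxycarbonyl)methyl]-5-{(tert-butyldimethylsilyloxy)[4-(tert-butyldimethylsilyloxy)phenyl]methyl}oxane | COC(=O)C(C(=O)OC)[C@H]2C[C@@H]([C@@H](O[Si](C)(C)C(C)(C)C)c3ccc(O[Si](C)(C)C(C)(C)C)cc3)CO[C@H]2c2ccc(OS(C)(=O)=O)cc2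
A6 | alternative 3 | (R)-[4-(tert-butyldimethylsilyloxy)phenyl][(1S)-cyclohex-3-en-1-yl]methanol | O[C@H]([C@@H]1CC=CCC1)c1ccc(O[Si](C)(C)C(C)(C)C)cc1
A7 | alternative 3 | formaldehyde | C=O
A8 | alternative 3 | 2-[4-(tert-butyldimethylsilyloxy)phenyl]-3-oxabicyclo[3.3.1]non-6-ene with equatorial aryl group | C1[C@H]2C[C@@H](C=C1)CO[C@H]2c1ccc(O[Si](C)(C)C(C)(C)C)cc1
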